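## Retrosynthetic overview

1. Plan in one line: geranylgeraniol 1 → acetate 2 → cyclic acetate 3 (in the flask) → cyclic C20 alcohol 4; 4 + α-linolenic acid 5 → target 6.
2. Key disconnection: the ester C–O bond of 6, cut to 4 and 5. It is made last, so the skipped Z,Z,Z-triene of 5 never meets acid and the C20 and C18 halves are joined convergently.
3. Second disconnection: the ring bond C1'–C6' of 4 (C10–C15 of the open chain), back to the all-E tetraene 2. Forward, a catalytic enantioselective tail-selective cycloisomerisation (new) closes the ring and sets the one stereocentre.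
4. Ring order: there is one ring, the cyclohexene, closed in step 2. The acetate of 2 masks the hydroxyl, switches off the 2,3-alkene, and is removed in the same flask.
5. The two E and three Z chain alkenes of 6 are bought in 1 (annatto-derived, sold in bulk) and 5 (flaxseed-derived); nothing else is protected.

Assumption: "IDPi acid" is the C2-symmetric imidodiphosphorimidate Brønsted acid in which two (S)-3,3'-bis[3,5-bis(trifluoromethyl)phenyl]-1,1'-binaphthalene-2,2'-diyl phosphorus units are bridged by one nitrogen and each phosphorus carries an N–SO2CF3 imido group (one acidic N–H); its (S,S) form is assumed to give the (S) ring, and if a first screen shows the opposite sense the (R,R) acid from (R)-BINOL is used instead.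

## Route

Step 1
Reactants: 1 (2E,6E,10E)-geranylgeraniol
Product: 2 (2E,6E,10E)-geranylgeranyl acetate
Conditions: Ac2O (1.5 equiv), pyridine (3 equiv), DMAP (5 mol%), CH2Cl2, 0 → 23 °C; silver nitrate (AgNO3)-impregnated silica if 2Z isomer is present
Reagents that add atoms: acetic anhydride, CC(=O)OC(C)=O
Why: DMAP-catalysed acylation of the primary allylic alcohol (nucleophilic acyl substitution) is essentially quantitative under basic conditions that leave the four trisubstituted alkenes and their E geometry untouched, and the acetoxy group then masks the hydroxyl and deactivates the 2,3-alkene toward protonation in step 2; no stereocentre is formed.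

Step 2
Reactants: 2 (2E,6E,10E)-geranylgeranyl acetate
Product: 4 (2E,6E)-3,7-dimethyl-9-[(1S)-2,6,6-trimethylcyclohex-2-en-1-yl]nona-2,6-dien-1-ol, via cyclic acetate 3 (not isolated)
Conditions: (S,S)-IDPi acid [Ar = 3,5-(CF3)2C6H3, N-SO2CF3] (3 mol%), CH2Cl2/(CF3)3COH 9:1, 0.02 M, –60 °C; Et3N, evaporate; then K2CO3 (0.3 equiv), MeOH, 23 °C
Reagents that add atoms: none
Why: Proposed new method: tail-selective enantioselective protonative monocyclisation (a catalytic cycloisomerisation); mechanistic reasoning: the N–H proton sits at the bottom of the chiral cleft of the confined acid and can be reached only by the chain-end isopropylidene (the 6,7- and 10,11-alkenes carry chain on both sides, the 2,3-alkene is switched off by the allylic acetoxy group), protonation at C14 is concerted with anti attack of the 10,11-alkene on C15 through a cleft-bound chair (Stork–Eschenmoser-type cation–olefin addition), so the enantioface of the 10,11-alkene that the cleft exposes fixes C10, the future ring C1, as S; the ring C2 cation then sits as a contact ion pair in a cleft too small for a second chair fold and, at –60 °C in a weakly ionising medium, loses the neighbouring ring CH2 proton to the counter-anion faster than the 6,7-alkene can add (E1, kinetic endocyclic alpha olefin as in the H3PO4 cyclisation of pseudoionone to α-ionone), which returns the acid; closest known reaction type: confined chiral Brønsted acid and Lewis acid-assisted chiral Brønsted acid polyene cyclisations, which start at the terminal alkene but run on to polycycles ended by an internal oxygen or aryl nucleophile, and superacid cyclisations of polyprenyl acetates, which show that the allylic acetate survives; stopping cleanly at the monocyclic alpha olefin of an open C20 chain with enantiocontrol has not been shown; the cyclic acetate 3 is then cleaved in the same flask by K2CO3/MeOH transesterification.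

Step 3
Reactants: 4 (2E,6E)-3,7-dimethyl-9-[(1S)-2,6,6-trimethylcyclohex-2-en-1-yl]nona-2,6-dien-1-ol; 5 α-linolenic acid, (9Z,12Z,15Z)-octadeca-9,12,15-trienoic acid (1.05 equiv)
Product: 6 (2E,6E)-3,7-dimethyl-9-[(1S)-2,6,6-trimethylcyclohex-2-en-1-yl]nona-2,6-dien-1-yl (9Z,12Z,15Z)-octadeca-9,12,15-trienoate
Conditions: DCC (1.1 equiv), DMAP (10 mol%), BHT (trace), CH2Cl2, 0 → 23 °C, argon, dark
Reagents that add atoms: none
Why: Steglich esterification (carbodiimide activation with DMAP acyl transfer) forms the key ester C–O bond under neutral conditions at or below room temperature, so the allylic alcohol cannot ionise, the ring alkene cannot migrate (the S centre is untouched) and the skipped Z,Z,Z-triene is neither isomerised nor conjugated.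

## Compound list

1 | (2E,6E,10E)-3,7,11,15-tetramethylhexadeca-2,6,10,14-tetraen-1-ol (geranylgeraniol) | OC/C=C(\C)CC/C=C(\C)CC/C=C(\C)CCC=C(C)C | starting material
2 | (2E,6E,10E)-3,7,11,15-tetramethylhexadeca-2,6,10,14-tetraen-1-yl acetate (geranylgeranyl acetate) | CC(=O)OC/C=C(\C)CC/C=C(\C)CC/C=C(\C)CCC=C(C)C | intermediate
3 | (2E,6E)-3,7-dimethyl-9-[(1S)-2,6,6-trimethylcyclohex-2-en-1-yl]nona-2,6-dien-1-yl acetate (cyclic acetate) | CC(=O)OC/C=C(\C)CC/C=C(\C)CC[C@@H]1C(C)=CCCC1(C)C | intermediate
4 | (2E,6E)-3,7-dimethyl-9-[(1S)-2,6,6-trimethylcyclohex-2-en-1-yl]nona-2,6-dien-1-ol | OC/C=C(\C)CC/C=C(\C)CC[C@@H]1C(C)=CCCC1(C)C | intermediate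
5 | (9Z,12Z,15Z)-octadeca-9,12,15-trienoic acid (α-linolenic acid) | CC/C=C\C/C=C\C/C=C\CCCCCCCC(=O)O | starting material
6 | (2E,6E)-3,7-dimethyl-9-[(1S)-2,6,6-trimethylcyclohex-2-en-1-yl]nona-2,6-dien-1-yl (9Z,12Z,15Z)-octadeca-9,12,15-trienoate | CC/C=C\C/C=C\C/C=C\CCCCCCCC(=O)OC/C=C(\C)CC/C=C(\C)CC[C@@H]1C(C)=CCCC1(C)C | target

## Step count and risk

Total step count: 3. Longest linear sequence: 3 (1 → 2 → 4 → 6; 5 enters in the last step).

**Most likely to fail: step 2 (the proposed new step).**
- What can go wrong: protonation at an internal alkene, onward closure to bicyclic products, beta or exocyclic olefin isomers, low ee, or ionisation of the allylic acetate in the fluorinated medium.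
- First response within the step: change the 3,3'-aryl groups and lower the fluoroalcohol content.
- Fallback (known chemistry only): it does not set out from a numbered compound, because none of 1, 2 or 3 is used; it starts from two other bulk terpenoids and comes back to the route at alcohol 4.
  - Ring half: geranic acid F1 is cyclised with 85% H3PO4 to (±)-α-cyclogeranic acid F2. F2 is resolved by crystallisation of a 1-phenylethylammonium salt to (S)-α-cyclogeranic acid F3. LiAlH4 in Et2O reduces it to (S)-α-cyclogeraniol F4. PhSSPh/Bu3P in pyridine gives the phenyl sulfide F5, and H2O2 with catalytic (NH4)6Mo7O24 in EtOH gives the phenyl sulfone F6 without touching the ring alkene.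
  - Chain half: geranyl acetate F7 is oxidised at its E-methyl group with catalytic SeO2/t-BuOOH to (2E,6E)-8-hydroxygeranyl acetate F8. CBr4/PPh3 converts it to (2E,6E)-8-bromogeranyl acetate F9.
  - Union: the lithio derivative of F6 (n-BuLi, THF/DMPU, –78 °C) is alkylated with F9 to the sulfonyl acetate F10 (Julia-type sulfone alkylation; the alkene geometry comes from F7 and the ring stereocentre from the resolution). Sodium amalgam (Na/Hg) with Na2HPO4 in MeOH/THF at –20 °C removes the sulfonyl group while methoxide cleaves the acetate, which gives 4 for step 3.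

**Second: step 3.**
- What can go wrong: N-acylurea formation, or autoxidation of the bis-allylic positions of 5 during coupling and chromatography.
- Fallback: it sets out from 4 and comes back at 6, forming the C–O bond by O-alkylation instead of acyl substitution. MsCl, LiCl and 2,4,6-collidine in DMF at 0 °C convert 4 without allylic transposition into the allylic chloride F11. F11 is displaced by the caesium salt of 5 (Cs2CO3, DMF, 23 °C) to give 6.

**Third: step 1.**
- What can go wrong: little, apart from 2Z isomer carried in from commercial 1 and any allylic transposition if the medium turns acidic.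
- Fallback: it sets out from 1 and comes back at 2, replacing anhydride chemistry by enzymatic acyl transfer. Immobilised Candida antarctica lipase B with vinyl acetate in hexane at 30 °C acetylates the primary alcohol under neutral conditions. This fallback makes no new compound (entry F0).

## Further compounds

F0 | step 1 | none | none
F1 | step 2 | (2E)-geranic acid (the commercial E/Z mixture serves) | CC(C)=CCC/C(C)=C/C(=O)O
F2 | step 2 | (±)-α-cyclogeranic acid, 2,6,6-trimethylcyclohex-2-ene-1-carboxylic acid | OC(=O)C1C(C)=CCCC1(C)C
F3 | step 2 | (S)-α-cyclogeranic acid | OC(=O)[C@@H]1C(C)=CCCC1(C)C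
F4 | step 2 | (S)-α-cyclogeraniol, [(1S)-2,6,6-trimethylcyclohex-2-en-1-yl]methanol | OC[C@@H]1C(C)=CCCC1(C)C
F5 | step 2 | phenyl [(1S)-2,6,6-trimethylcyclohex-2-en-1-yl]methyl sulfide | c1ccccc1SC[C@@H]2C(C)=CCCC2(C)C
F6 | step 2 | phenyl [(1S)-2,6,6-trimethylcyclohex-2-en-1-yl]methyl sulfone | O=S(=O)(C[C@@H]1C(C)=CCCC1(C)C)c1ccccc1
F7 | step 2 | geranyl acetate | CC(=O)OC/C=C(\C)CCC=C(C)C
F8 | step 2 | (2E,6E)-8-hydroxy-3,7-dimethylocta-2,6-dien-1-yl acetate | CC(=O)OC/C=C(\C)CC/C=C(\C)CO
F9 | step 2 | (2E,6E)-8-bromo-3,7-dimethylocta-2,6-dien-1-yl acetate | CC(=O)OC/C=C(\C)CC/C=C(\C)CBr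
F10 | step 2 | (2E,6E)-3,7-dimethyl-9-(phenylsulfonyl)-9-[(1S)-2,6,6-trimethylcyclohex-2-en-1-yl]nona-2,6-dien-1-yl acetate (both C9 epimers) | CC(=O)OC/C=C(\C)CC/C=C(\C)CC([C@@H]1C(C)=CCCC1(C)C)S(=O)(=O)c1ccccc1
F11 | step 3 | (2E,6E)-1-chloro-3,7-dimethyl-9-[(1S)-2,6,6-trimethylcyclohex-2-en-1-yl]nona-2,6-diene | ClC/C=C(\C)CC/C=C(\C)CC[C@@H]1C(C)=CCCC1(C)C
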